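Count the pool.

    bis adduct ⇌ isomer of the product (K1 = 1.1, k1 = 0.00107 s⁻¹)
    reagent + first product → bis adduct + by-product (k2 = 0.00449 M⁻¹ s⁻¹)
    substrate + reagent → first product + by-product (k3 = 0.00303 M⁻¹ s⁻¹)
    reagent + bis adduct → triple product + by-product (k4 = 0.0133 M⁻¹ s⁻¹)
    bis adduct + by-product → side product (k5 = 0.00748 M⁻¹ s⁻¹)
    bis adduct → over-reaction product (k6 = 7.41 × 10⁻⁸ s⁻¹)

| flask | substrate | reagent | time | remark |
|---|---|---|---|---|
| east | 0.19 M | 1.00 equiv | 40 min | a closed flask charged with all of it at once and left for 40 min |
| north-east | 0.19 M | 1.00 equiv |  | a single well-mixed tank run continuously and read at steady state, 40 min in it on average |
| south | 0.19 M (fed, over 32.0 min) | 1.00 equiv | 40 min | all but substrate at the start; substrate goes in evenly over 32.0 min, the run ends at 40 min |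
| north | 0.19 M | 1.00 equiv (fed, over 32.0 min) | 40 min | a stirred flask in which reagent is dosed at a steady rate over 32.0 min without added volume, worked up at 40 min |

1. the set-up with the highest share of bis adduct in all that became bis adduct or triple product or side product or isomer of the product, at the outlet or at the end ("none" if the first two lie within 2 percentage points) (east / north-east / south / north / none)
2. share of bis adduct in all that became bis adduct or triple product or side product or isomer of the product, at the outlet or at the end, east
3. share of bis adduct in all that became bis adduct or triple product or side product or isomer of the product, at the outlet or at the end, north-east
4. share of bis adduct in all that became bis adduct or triple product or side product or isomer of the product, at the outlet or at the end, south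
5. share of bis adduct in all that became bis adduct or triple product or side product or isomer of the product, at the outlet or at the end, north

- the stated concentrations are those of everything mixed, before any reaction; amounts are the same in each set-up
- the feed brings no volume worth counting
- the share counts what is present at the end, not what went on to other products
- run time (east): 40 min

Let D be bis adduct, I the isomer of the product, B reagent and P by-product. The pool is what the share counts: bis adduct, isomer, triple product and side product. The share is D over the pool, so you work with its reciprocal, whose terms add.

The tank, with mean residence time τ = 40 min, gives this by hand. The step to over-reaction product makes no difference there. The pool leaves by the outlet, so it equals τ times its inflow. That inflow must balance D's outflow, its net loss to I, and two pseudo-first-order drains, 0.0133 M⁻¹ s⁻¹ on B and 0.00748 M⁻¹ s⁻¹ on P. Write u = 2.57 for the forward isomerisation over τ, and K = 1.1. The isomer term is then x = u/(1 + u/K) = 0.770, and the reciprocal is 1 + x + τ times the two drains.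

But B and P are unknown. Guess B = 0.0760 M and take P as the reagent spent, 0.114 M. Then N, the pool held per unit of bis adduct in the tank, is 6.24, a share of 16.0%.

Is the guess consistent? At that B, the substrate left is 64.4% of its charge, and 16.0% of the charge enters the pool. Adding the triple product, reagent spent comes back as 57.8% of the charge, against 60.0% assumed, so the guess stands.

Side product, however, consumes by-product, 5.25% of the charge. Taking that off P gives N = 5.99, so you commit to a tank share between 16.0% and 16.7%.

The objection to going further is that in the flasks the concentrations move, and N was built for a steady tank. In closed east, bis adduct's half-life by step 4 alone at charged concentrations, 4.6 min, is shorter than the 11 min of step 1's forward rate alone, and that is short against 40 min. So you expect east near the tank. For the dosed flasks, south and north, you commit to no figure and no order.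

The forecast gives 16.2% for east, 16% for north-east, 23.4% for south and 30% for north, and picks north, holding that “slow reagent dosing helps most”. The simulation gives 17.1%, 16.4%, 24.1% and 30.2% in that order, and its best is north. The largest single effect behind north's place is the slow dosing of reagent: without that dosing, north's share falls from 30.2% to 17.1%.

The tank's share means N = 6.10, against your 6.24. Part of that 16.4% rests on the wearing away of reagent. Hold B at the charge in the same tank and take P at the charge too, and N becomes 11.2, a share of 8.93%. The simulated run with reagent held gives 8.75%.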